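**Retrosynthetic overview**
1. Feature: ring A (C10–C11–C12–C13–C14) carries C9 (on C10), C1 (on C11) and C15 (on C14) on one face and the C14 methyl on the other. This is the pattern left when a cis-2,3-disubstituted 1-methylcyclohexene syn-oxide contracts by a shift of C10 from C15 to C14.
2. Ring C (C1–C11, eleven-membered) is opened at C1–C2: Nozaki–Hiyama–Kishi addition of a C1 alkenyl triflate to a C2 aldehyde, with C2 then fixed by oxidation and CBS reduction.
3. Ring B (C8, C9, C10, C14, C15, C16) is opened at C8=C9 (ring-closing metathesis). C7–C8 comes from a C2–C7 alkyllithium (C5 set by auxiliary-controlled allylation) and a Weinreb amide; C15/C16 come from a syn-glycolate aldol on the ring A aldehyde.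
4. The ring A aldehyde comes from InCl3 rearrangement of the syn-epoxide, which comes from hydroxyl-directed epoxidation of the endo Diels–Alder adduct of the (S)-lactate-derived diene and methyl acrylate.
5. Order of ring formation: sacrificial cyclohexene, ring A (contraction), ring B (metathesis), ring C (NHK).

Key step: step 10

Remark: C1–C16 are the sixteen ring carbons of the target in the order of its SMILES. The C1 ester of the cycloadduct is carried through the key step as its silyl-protected carbinol, because a free C9 hydroxyl cis to a C1 ester would lactonise. The carbinol carbons of 43 and 48 are carried as both epimers because each is oxidised in the next step. TBS = tert-butyldimethylsilyl, TES = triethylsilyl, PMB = 4-methoxybenzyl, Bn = benzyl, DMP = Dess–Martin periodinane, PPTS = pyridinium p-toluenesulfonate.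

**Route**

Step 1
Reactants: 1 ethyl (S)-lactate
Product: 2 ethyl (2S)-2-(TBS-oxy)propanoate
Conditions: TBSCl, imidazole, DMF, 0 °C → rt
Reagents that add atoms: tert-butyldimethylsilyl chloride, CC(C)(C)[Si](C)(C)Cl
Why: Standard silylation of the secondary hydroxyl leaves the lactate stereocentre (future C9) untouched.

Step 2
Reactants: 2 ethyl (2S)-2-(TBS-oxy)propanoate
Product: 3 (2S)-2-(TBS-oxy)propanal
Conditions: iBu2AlH (1.1 equiv), CH2Cl2, −78 °C; Rochelle salt work-up
Reagents that add atoms: none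
Why: Low-temperature half-reduction of the ester stops at the aluminium hemiacetal, which should release the α-silyloxy aldehyde on work-up without racemisation (used crude).

Step 3
Reactants: 3 (2S)-2-(TBS-oxy)propanal; 4 diethyl (2-oxopropyl)phosphonate
Product: 5 (3E,5S)-5-(TBS-oxy)hex-3-en-2-one
Conditions: LiCl, iPr2NEt, MeCN, rt
Reagents that add atoms: none
Why: Horner–Wadsworth–Emmons olefination under Masamune–Roush conditions should give the (E)-enone, the mild amine base sparing the epimerisable aldehyde.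

Step 4
Reactants: 5 (3E,5S)-5-(TBS-oxy)hex-3-en-2-one
Product: 6 tert-butyl(dimethyl){[(2S,3E)-5-methylhexa-3,5-dien-2-yl]oxy}silane
Conditions: Ph3PCH3Br, KN(SiMe3)2, THF, −78 → 0 °C
Reagents that add atoms: methyltriphenylphosphonium bromide, C[P+](c1ccccc1)(c1ccccc1)c1ccccc1.[Br-]
Why: Wittig methylenation by 1,2-addition of the non-stabilised ylide converts the ketone into the 2-methyl-1,3-diene and leaves the (E)-alkene and C9 unchanged.

Step 5
Reactants: 6 (S,E)-silyloxy diene; 7 methyl acrylate
Product: 8 methyl (1R,2S)-2-[(1S)-1-(TBS-oxy)ethyl]-4-methylcyclohex-3-ene-1-carboxylate (C9 and C1 arms cis)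
Conditions: Me2AlCl (0.2 equiv), CH2Cl2, −78 → −20 °C
Reagents that add atoms: none
Why: In this Lewis-acid-catalysed Diels–Alder reaction the terminal alkyl group and the 3-methyl group of the diene both direct the ester-bearing carbon next to C10 ("ortho/para" rule), the endo transition state places the C9 and C1 arms cis, and the acrylate is expected to add to the diene face opposite the OTBS group in the conformer that holds the C9–H bond in the diene plane, which sets C10 (S) and C11 (R).

Step 6
Reactants: 8 Diels–Alder ester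
Product: 9 {(1R,2S)-2-[(1S)-1-(TBS-oxy)ethyl]-4-methylcyclohex-3-en-1-yl}methanol
Conditions: LiAlH4, THF, 0 °C
Reagents that add atoms: none
Why: Hydride reduction of the ester to the primary alcohol removes the epimerisable, lactone-prone carbonyl at C1 before the C9 hydroxyl is freed.

Step 7
Reactants: 9 silyloxy alcohol
Product: 10 (1S)-1-[(1S,6R)-6-(hydroxymethyl)-3-methylcyclohex-2-en-1-yl]ethan-1-ol
Conditions: Bu4NF, THF, 0 °C → rt
Reagents that add atoms: none
Why: Fluoride cleavage of the secondary TBS ether frees the homoallylic C9 hydroxyl needed to direct the epoxidation.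

Step 8
Reactants: 10 cyclohexene diol
Product: 11 (1S)-1-[(1R,2S,3R,6S)-3-(hydroxymethyl)-6-methyl-7-oxabicyclo[4.1.0]heptan-2-yl]ethan-1-ol (epoxide oxygen cis to both arms)
Conditions: VO(acac)2 (5 mol%), t-BuOOH, CH2Cl2, 0 °C → rt
Reagents that add atoms: tert-butyl hydroperoxide, CC(C)(C)OO
Why: Vanadium-catalysed epoxidation directed by the homoallylic C9 hydroxyl (and the C1 hydroxyl on the same face) should deliver oxygen to the face of C14=C15 that carries both arms, setting C14 and C15.

Step 9
Reactants: 11 syn-epoxy diol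
Product: 13 epoxide precursor (C1–O-TBS and C9–O-TES ether of 11), via primary TBS ether 12 (not isolated)
Conditions: TBSCl (1.05 equiv), imidazole, DMF, −10 °C; then TESCl, rt
Reagents that add atoms: tert-butyldimethylsilyl chloride, CC(C)(C)[Si](C)(C)Cl; triethylsilyl chloride, CC[Si](CC)(CC)Cl
Why: Sequential silylation, the unhindered primary hydroxyl reacting first, gives two non-nucleophilic ethers that can later be removed in the order C9 then C1.

Step 10
Reactants: 13 epoxide precursor
Product: 14 (1S,2R,3R)-3-(TBS-oxymethyl)-1-methyl-2-[(1S)-1-(TES-oxy)ethyl]cyclopentane-1-carbaldehyde (ring A aldehyde; C15, C9 and C1 mutually cis)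
Conditions: InCl3 (0.2 equiv), THF, rt
Reagents that add atoms: none
Why: InCl3 binds the epoxide oxygen and the tertiary C14–O bond lengthens; as it breaks, the ring bond C15–C10 shifts to the rear lobe at C14 while C15 becomes the carbonyl carbon, so C10–C14 forms, C10–C15 breaks and the cyclohexane contracts to ring A (Meinwald rearrangement, the semipinacol ring contraction known for 1-methylcyclohexene oxides giving 1-methylcyclopentanecarbaldehydes). Ring A is therefore closed by a 1,2-alkyl shift (ring contraction) and not by a cyclisation. The shift is suprafacial and anti, so C10 keeps its configuration and C14 is inverted; the new quaternary centre C14 is thus fixed by the epoxide configuration from step 8, and C15 ends on the face the oxygen occupied, cis to C9 and C1. The step needs migration of C10 and not of the C15 hydride: in the half-chair formed as C14–O ionises the oxygen on C15 is pseudo-axial, the C15–H bond lies near the nodal plane of the developing p orbital and only the C15–C10 bond overlaps with its rear lobe, and C10 is a branched secondary carbon, a better migrating group than the ring CH2 of the parent system. The two silyl ethers are poor nucleophiles and sit on the epoxide face, so they cannot reach the rear of C14, and a catalytic, weakly ionising Lewis acid in THF should avoid a long-lived cation that could ring-flip and shift hydride.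

Step 11
Reactants: 15 (4S)-4-benzyl-1,3-oxazolidin-2-one; 16 (benzyloxy)acetyl chloride
Product: 17 (4S)-4-benzyl-3-[(benzyloxy)acetyl]-1,3-oxazolidin-2-one
Conditions: Et3N, DMAP (cat.), CH2Cl2, 0 °C → rt
Reagents that add atoms: none
Why: DMAP-catalysed N-acylation of the oxazolidinone with the acid chloride gives the glycolate imide.

Step 12
Reactants: 17 glycolate imide; 14 ring A aldehyde
Product: 19 (4S)-4-benzyl-3-[(2S,3R)-2-(benzyloxy)-3-hydroxy-3-(ring A)propanoyl]-1,3-oxazolidin-2-one (C16 S and C15 R), via boron enolate 18 (not isolated)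
Conditions: Bu2BOTf, Et3N, CH2Cl2, −78 → 0 °C; then 14, −78 → 0 °C; pH 7 buffer, MeOH, H2O2
Reagents that add atoms: none
Why: In this Evans syn-glycolate aldol the (Z)-boron enolate reacts through a Zimmerman–Traxler chair on the face set by the (S)-benzyl auxiliary, which should give the syn adduct (the C15/C16 trans-diol of ring B) under reagent control despite the α-quaternary aldehyde.

Step 13
Reactants: 19 syn-aldol adduct
Product: 20 (2S,3R)-2-(benzyloxy)-3-hydroxy-N-methoxy-N-methyl-3-(ring A)propanamide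
Conditions: MeONHMe·HCl, AlMe3, THF, −20 → 0 °C
Reagents that add atoms: N,O-dimethylhydroxylamine hydrochloride, CNOC.Cl
Why: Aluminium-amide transamination of the β-hydroxy imide gives the Weinreb amide and releases the auxiliary, the free C15 hydroxyl favouring exocyclic cleavage.

Step 14
Reactants: 20 benzyloxy Weinreb amide
Product: 21 (2S,3R)-2,3-dihydroxy Weinreb amide
Conditions: H2 (1 atm), Pd(OH)2/C, EtOAc, rt
Reagents that add atoms: none
Why: Hydrogenolysis of the benzyl ether is clean here because no alkene is present and the silyl ethers and the N–O bond survive in EtOAc.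

Step 15
Reactants: 21 diol Weinreb amide
Product: 22 (2S,3R)-2,3-bis(TBS-oxy) Weinreb amide
Conditions: TBSOTf, 2,6-lutidine, CH2Cl2, 0 °C → rt
Reagents that add atoms: tert-butyldimethylsilyl triflate, CC(C)(C)[Si](C)(C)OS(=O)(=O)C(F)(F)F
Why: The silyl triflate silylates both secondary hydroxyls, including the hindered C15 one, without touching the TES ether.

Step 16
Reactants: 23 methyl 5,5-dimethoxypentanoate
Product: 24 lithium 5,5-dimethoxypentanoate
Conditions: LiOH·H2O (1.0 equiv), THF–H2O, rt; evaporate and dry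
Reagents that add atoms: lithium hydroxide, [Li+].[OH-]
Why: Saponification to the isolated lithium carboxylate avoids any acid contact of the dimethyl acetal.

Step 17
Reactants: 24 lithium 5,5-dimethoxypentanoate; 25 (4R)-4-benzyl-1,3-oxazolidin-2-one
Product: 27 (4R)-4-benzyl-3-(5,5-dimethoxypentanoyl)-1,3-oxazolidin-2-one, via mixed anhydride 26 (not isolated)
Conditions: PivCl, THF, −20 °C; then 25, Et3N, LiCl, −20 °C → rt
Reagents that add atoms: none
Why: The mixed pivalic anhydride acylates the oxazolidinone at the less hindered carbonyl under LiCl/Et3N activation.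

Step 18
Reactants: 27 acyl oxazolidinone
Product: 29 (4R)-4-benzyl-3-[(2S)-2-(3,3-dimethoxypropyl)pent-4-enoyl]-1,3-oxazolidin-2-one, via sodium enolate 28 (not isolated)
Conditions: NaN(SiMe3)2, THF, −78 °C; then allyl iodide, −78 → −45 °C
Reagents that add atoms: allyl iodide, C=CCI
Why: In this Evans alkylation the chelated (Z)-sodium enolate is allylated on the face opposite the benzyl group, which sets C5.

Step 19
Reactants: 29 allylated imide
Product: 30 (2S)-2-(3,3-dimethoxypropyl)pent-4-en-1-ol
Conditions: LiBH4, H2O (1 equiv), Et2O, 0 °C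
Reagents that add atoms: none
Why: Reductive removal of the auxiliary gives the primary alcohol while the acetal and alkene are inert.

Step 20
Reactants: 30 primary alcohol
Product: 31 1-({[(2S)-2-(3,3-dimethoxypropyl)pent-4-en-1-yl]oxy}methyl)-4-methoxybenzene
Conditions: NaH, PMBCl, Bu4NI (cat.), DMF, 0 °C → rt
Reagents that add atoms: 4-methoxybenzyl chloride, COc1ccc(CCl)cc1
Why: Williamson etherification protects the C5 hydroxymethyl as a PMB ether, which is orthogonal to every silyl group used.

Step 21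
Reactants: 31 PMB ether
Product: 33 (3S)-6,6-dimethoxy-3-(PMB-oxymethyl)hexan-1-ol, via aldehyde 32 (not isolated)
Conditions: OsO4 (2 mol%), NaIO4, 2,6-lutidine, dioxane–H2O, rt; then NaBH4, MeOH, 0 °C
Reagents that add atoms: osmium tetroxide, O=[Os](=O)(=O)=O; sodium periodate, [Na+].[O-]I(=O)(=O)=O
Why: Lemieux–Johnson cleavage shortens the allyl group to the two-carbon C6–C7 arm and borohydride reduces the aldehyde, the buffered conditions sparing the PMB ether and acetal.

Step 22
Reactants: 33 primary alcohol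
Product: 34 1-({[(2S)-2-(2-iodoethyl)-5,5-dimethoxypentyl]oxy}methyl)-4-methoxybenzene (C2–C7 fragment)
Conditions: I2, PPh3, imidazole, CH2Cl2, 0 °C → rt
Reagents that add atoms: iodine, II
Why: Appel-type iodination of the primary alcohol proceeds under imidazole buffering, which protects the acetal.

Step 23
Reactants: 34 C2–C7 iodide; 22 bis-TBS Weinreb amide
Product: 36 C8 ketone (C7–C8 joined; C16 S and C15 R bis-TBS ether), via alkyllithium 35 (not isolated)
Conditions: 34, t-BuLi (2 equiv), Et2O–pentane, −78 °C; then 22, −78 → −20 °C; aq. NH4Cl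
Reagents that add atoms: none
Why: Lithium–iodine exchange gives the primary alkyllithium, which adds once to the Weinreb amide through the chelated tetrahedral intermediate and so forms the C7–C8 bond as a ketone.

Step 24
Reactants: 36 C8 ketone
Product: 37 C9 alcohol (TES removed)
Conditions: PPTS (cat.), MeOH–CH2Cl2, 0 °C
Reagents that add atoms: none
Why: Acid-catalysed methanolysis cleaves the secondary TES ether well before any TBS ether, and the dimethyl acetal only exchanges degenerately in methanol.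

Step 25
Reactants: 37 C9 alcohol
Product: 38 C8/C9 diketone
Conditions: DMP, NaHCO3, CH2Cl2, 0 °C → rt
Reagents that add atoms: none
Why: Buffered Dess–Martin oxidation gives the C9 methyl ketone without epimerising C10 or C16.

Step 26
Reactants: 38 diketone
Product: 39 diene (C8 methylidene and C10 isopropenyl)
Conditions: Cp2TiMe2, toluene, 70 °C, dark
Reagents that add atoms: dimethyltitanocene, C[Ti](C)(C1C=CC=C1)C1C=CC=C1
Why: Petasis methylenation converts both ketones into 1,1-disubstituted alkenes under non-basic conditions, so the α-centres C10 and C16 should not epimerise.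

Step 27
Reactants: 39 diene
Product: 40 rings A and B (tetrasubstituted C8=C9 alkene)
Conditions: second-generation Hoveyda–Grubbs catalyst RuCl2(H2IMes)(=CH-C6H4-2-OiPr) (20 mol%), toluene (2 mM), 100 °C, Ar sparge
Reagents that add atoms: none
Why: Ring-closing metathesis of the two 1,1-disubstituted alkenes closes the six-membered ring B with loss of ethene, a known if demanding route to tetrasubstituted cyclohexenes that is helped by the cis arrangement of the two arms on ring A.

Step 28
Reactants: 40 tris-TBS ether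
Product: 41 C1 primary alcohol
Conditions: HF·pyridine, pyridine, THF, 0 °C → rt
Reagents that add atoms: none
Why: Buffered HF·pyridine removes the primary TBS ether selectively in the presence of the two secondary ones.

Step 29
Reactants: 41 C1 alcohol
Product: 42 C1 aldehyde
Conditions: DMP, NaHCO3, CH2Cl2, 0 °C
Reagents that add atoms: none
Why: Buffered Dess–Martin oxidation gives the aldehyde without epimerising C11 (used at once).

Step 30
Reactants: 42 C1 aldehyde
Product: 43 C1 methyl carbinol (both C1 epimers)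
Conditions: MeMgBr, THF, −78 °C
Reagents that add atoms: methylmagnesium bromide, C[Mg]Br
Why: Grignard addition installs the carbon that becomes the exocyclic methylene, and the new carbinol centre is removed in the next step.

Step 31
Reactants: 43 methyl carbinol
Product: 44 C1 methyl ketone
Conditions: DMP, NaHCO3, CH2Cl2, 0 °C → rt
Reagents that add atoms: none
Why: Dess–Martin oxidation converges both epimers to the methyl ketone.

Step 32
Reactants: 44 methyl ketone
Product: 46 C1 alkenyl triflate, via potassium enolate 45 (not isolated)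
Conditions: KN(SiMe3)2, THF, −78 °C; then Comins' reagent, −78 °C
Reagents that add atoms: N-(5-chloropyridin-2-yl)bis(trifluoromethanesulfonyl)imide, O=S(=O)(N(c1ccc(Cl)cn1)S(=O)(=O)C(F)(F)F)C(F)(F)F
Why: Kinetic deprotonation occurs at the methyl group and not at the hindered C11 methine, and O-triflation at −78 °C traps the terminal enolate before it can equilibrate.

Step 33
Reactants: 46 alkenyl triflate acetal
Product: 47 C2 aldehyde
Conditions: PPTS (cat.), acetone–H2O (10:1), 40 °C
Reagents that add atoms: water, O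
Why: Mild acid hydrolysis of the dimethyl acetal frees the C2 aldehyde while the alkenyl triflate, the PMB ether and the secondary TBS ethers are stable.

Step 34
Reactants: 47 triflate aldehyde
Product: 48 macrocyclic allylic alcohol (rings A, B and C; both C2 epimers)
Conditions: CrCl2 (10 equiv), NiCl2 (1 mol% of the CrCl2), DMF, rt, slow addition to 2 mM
Reagents that add atoms: none
Why: In this Nozaki–Hiyama–Kishi reaction nickel-catalysed formation of the alkenylchromium species at C1 and its addition to the C2 aldehyde at high dilution closes the eleven-membered ring C, the two chain ends being held on one face of ring A.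

Step 35
Reactants: 48 allylic alcohol
Product: 49 macrocyclic α-methylene ketone
Conditions: DMP, NaHCO3, CH2Cl2, 0 °C
Reagents that add atoms: none
Why: Oxidation of the allylic alcohol converges both C2 epimers to one enone.

Step 36
Reactants: 49 enone
Product: 50 (2S)-allylic alcohol
Conditions: (R)-2-methyl-CBS-oxazaborolidine (0.5 equiv), catecholborane, toluene, −78 °C
Reagents that add atoms: none
Why: In this Corey–Bakshi–Shibata reduction the α-branched alkenyl group acts as the large substituent, so the (R)-catalyst should deliver hydride to give the (2S) carbinol under reagent control, and catecholborane at −78 °C leaves the alkenes alone.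

Step 37
Reactants: 50 PMB ether
Product: 51 C2/C5-hydroxymethyl diol
Conditions: DDQ, CH2Cl2–pH 7 buffer, 0 °C
Reagents that add atoms: none
Why: Oxidative cleavage of the PMB ether is orthogonal to the silyl ethers.

Step 38
Reactants: 51 diol
Product: 52 diacetate bis-TBS ether
Conditions: Ac2O, pyridine, DMAP (cat.), CH2Cl2, 0 °C → rt
Reagents that add atoms: acetic anhydride, CC(=O)OC(C)=O
Why: Both free hydroxyls are acetylated while C15 and C16 remain silylated.

Step 39
Reactants: 52 diacetate bis-TBS ether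
Product: 53 target CNP0193272.1
Conditions: HF·pyridine, THF, 0 → 40 °C
Reagents that add atoms: none
Why: Fluoride-mediated cleavage of the two secondary TBS ethers frees the C15/C16 trans-diol under conditions that spare the acetates and both alkenes.

**Compound list**
1 | ethyl (S)-lactate | CCOC(=O)[C@H](C)O | starting material
2 | ethyl (2S)-2-(TBS-oxy)propanoate | CCOC(=O)[C@H](C)O[Si](C)(C)C(C)(C)C | intermediate
3 | (2S)-2-(TBS-oxy)propanal | O=C[C@H](C)O[Si](C)(C)C(C)(C)C | intermediate
4 | diethyl (2-oxopropyl)phosphonate | CCOP(=O)(CC(C)=O)OCC | starting material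
5 | (3E,5S)-5-(TBS-oxy)hex-3-en-2-one | CC(=O)/C=C/[C@H](C)O[Si](C)(C)C(C)(C)C | intermediate
6 | tert-butyl(dimethyl){[(2S,3E)-5-methylhexa-3,5-dien-2-yl]oxy}silane | C=C(C)/C=C/[C@H](C)O[Si](C)(C)C(C)(C)C | intermediate
7 | methyl acrylate | C=CC(=O)OC | starting material
8 | methyl (1R,2S)-2-[(1S)-1-(TBS-oxy)ethyl]-4-methylcyclohex-3-ene-1-carboxylate | CC1=C[C@H]([C@H](C)O[Si](C)(C)C(C)(C)C)[C@H](C(=O)OC)CC1 | intermediate
9 | {(1R,2S)-2-[(1S)-1-(TBS-oxy)ethyl]-4-methylcyclohex-3-en-1-yl}methanol | CC1=C[C@H]([C@H](C)O[Si](C)(C)C(C)(C)C)[C@H](CO)CC1 | intermediate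
10 | (1S)-1-[(1S,6R)-6-(hydroxymethyl)-3-methylcyclohex-2-en-1-yl]ethan-1-ol | CC1=C[C@H]([C@H](C)O)[C@H](CO)CC1 | intermediate
11 | (1S)-1-[(1R,2S,3R,6S)-3-(hydroxymethyl)-6-methyl-7-oxabicyclo[4.1.0]heptan-2-yl]ethan-1-ol (syn-epoxy diol) | C[C@]12CC[C@@H](CO)[C@@H]([C@H](C)O)[C@H]1O2 | intermediate
12 | primary TBS ether of 11 | C[C@]12CC[C@@H](CO[Si](C)(C)C(C)(C)C)[C@@H]([C@H](C)O)[C@H]1O2 | intermediate
13 | epoxide precursor: C1–O-TBS, C9–O-TES ether of 11 (epoxide across C14/C15 syn to both arms) | C[C@]12CC[C@@H](CO[Si](C)(C)C(C)(C)C)[C@@H]([C@H](C)O[Si](CC)(CC)CC)[C@H]1O2 | intermediate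
14 | (1S,2R,3R)-3-(TBS-oxymethyl)-1-methyl-2-[(1S)-1-(TES-oxy)ethyl]cyclopentane-1-carbaldehyde (ring A aldehyde) | O=C[C@@]1(C)CC[C@@H](CO[Si](C)(C)C(C)(C)C)[C@H]1[C@H](C)O[Si](CC)(CC)CC | intermediate
15 | (4S)-4-benzyl-1,3-oxazolidin-2-one | O=C1OC[C@H](Cc2ccccc2)N1 | starting material
16 | (benzyloxy)acetyl chloride | O=C(Cl)COCc1ccccc1 | starting material
17 | (4S)-4-benzyl-3-[(benzyloxy)acetyl]-1,3-oxazolidin-2-one | O=C1OC[C@H](Cc2ccccc2)N1C(=O)COCc1ccccc1 | intermediate
18 | (Z)-dibutylboron enolate of 17 | CCCCB(CCCC)O/C(=C\OCc1ccccc1)N1C(=O)OC[C@@H]1Cc1ccccc1 | intermediate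
19 | syn-aldol adduct, (2S,3R)-2-benzyloxy-3-hydroxy acyl oxazolidinone on ring A | O=C1OC[C@H](Cc2ccccc2)N1C(=O)[C@@H](OCc1ccccc1)[C@H](O)[C@@]3(C)CC[C@@H](CO[Si](C)(C)C(C)(C)C)[C@H]3[C@H](C)O[Si](CC)(CC)CC | intermediate
20 | (2S,3R)-2-benzyloxy-3-hydroxy Weinreb amide | CON(C)C(=O)[C@@H](OCc1ccccc1)[C@H](O)[C@@]2(C)CC[C@@H](CO[Si](C)(C)C(C)(C)C)[C@H]2[C@H](C)O[Si](CC)(CC)CC | intermediate
21 | (2S,3R)-2,3-dihydroxy Weinreb amide | CON(C)C(=O)[C@@H](O)[C@H](O)[C@@]2(C)CC[C@@H](CO[Si](C)(C)C(C)(C)C)[C@H]2[C@H](C)O[Si](CC)(CC)CC | intermediate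
22 | (2S,3R)-2,3-bis(TBS-oxy) Weinreb amide | CON(C)C(=O)[C@@H](O[Si](C)(C)C(C)(C)C)[C@H](O[Si](C)(C)C(C)(C)C)[C@@]2(C)CC[C@@H](CO[Si](C)(C)C(C)(C)C)[C@H]2[C@H](C)O[Si](CC)(CC)CC | intermediate
23 | methyl 5,5-dimethoxypentanoate | COC(=O)CCCC(OC)OC | starting material
24 | lithium 5,5-dimethoxypentanoate | [Li+].[O-]C(=O)CCCC(OC)OC | intermediate
25 | (4R)-4-benzyl-1,3-oxazolidin-2-one | O=C1OC[C@@H](Cc2ccccc2)N1 | starting material
26 | 5,5-dimethoxypentanoic pivalic anhydride | CC(C)(C)C(=O)OC(=O)CCCC(OC)OC | intermediate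
27 | (4R)-4-benzyl-3-(5,5-dimethoxypentanoyl)-1,3-oxazolidin-2-one | O=C1OC[C@@H](Cc2ccccc2)N1C(=O)CCCC(OC)OC | intermediate
28 | (Z)-sodium enolate of 27 | [Na+].[O-]/C(=C\CCC(OC)OC)N1C(=O)OC[C@H]1Cc1ccccc1 | intermediate
29 | (4R)-4-benzyl-3-[(2S)-2-(3,3-dimethoxypropyl)pent-4-enoyl]-1,3-oxazolidin-2-one | O=C1OC[C@@H](Cc2ccccc2)N1C(=O)[C@H](CC=C)CCC(OC)OC | intermediate
30 | (2S)-2-(3,3-dimethoxypropyl)pent-4-en-1-ol | OC[C@H](CC=C)CCC(OC)OC | intermediate
31 | 1-({[(2S)-2-(3,3-dimethoxypropyl)pent-4-en-1-yl]oxy}methyl)-4-methoxybenzene | COc1ccc(COC[C@H](CC=C)CCC(OC)OC)cc1 | intermediate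
32 | (3S)-6,6-dimethoxy-3-(PMB-oxymethyl)hexanal | O=CC[C@@H](COCc1ccc(OC)cc1)CCC(OC)OC | intermediate
33 | (3S)-6,6-dimethoxy-3-(PMB-oxymethyl)hexan-1-ol | OCC[C@@H](COCc1ccc(OC)cc1)CCC(OC)OC | intermediate
34 | 1-({[(2S)-2-(2-iodoethyl)-5,5-dimethoxypentyl]oxy}methyl)-4-methoxybenzene (C2–C7 fragment) | ICC[C@@H](COCc1ccc(OC)cc1)CCC(OC)OC | intermediate
35 | primary alkyllithium from 34 | [Li]CC[C@@H](COCc1ccc(OC)cc1)CCC(OC)OC | intermediate
36 | C8 ketone (C2 acetal, C5 PMB-oxymethyl, C15/C16 bis-TBS, C9–O-TES, C1–O-TBS) | COC(OC)CC[C@H](COCc1ccc(OC)cc1)CCC(=O)[C@@H](O[Si](C)(C)C(C)(C)C)[C@H](O[Si](C)(C)C(C)(C)C)[C@@]2(C)CC[C@@H](CO[Si](C)(C)C(C)(C)C)[C@H]2[C@H](C)O[Si](CC)(CC)CC | intermediate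
37 | C9 alcohol of 36 | COC(OC)CC[C@H](COCc1ccc(OC)cc1)CCC(=O)[C@@H](O[Si](C)(C)C(C)(C)C)[C@H](O[Si](C)(C)C(C)(C)C)[C@@]2(C)CC[C@@H](CO[Si](C)(C)C(C)(C)C)[C@H]2[C@H](C)O | intermediate
38 | C8/C9 diketone | COC(OC)CC[C@H](COCc1ccc(OC)cc1)CCC(=O)[C@@H](O[Si](C)(C)C(C)(C)C)[C@H](O[Si](C)(C)C(C)(C)C)[C@@]2(C)CC[C@@H](CO[Si](C)(C)C(C)(C)C)[C@H]2C(C)=O | intermediate
39 | diene (C8 methylidene, C10 isopropenyl) | COC(OC)CC[C@H](COCc1ccc(OC)cc1)CCC(=C)[C@@H](O[Si](C)(C)C(C)(C)C)[C@H](O[Si](C)(C)C(C)(C)C)[C@@]2(C)CC[C@@H](CO[Si](C)(C)C(C)(C)C)[C@H]2C(C)=C | intermediate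
40 | rings A/B tris-TBS ether (C8=C9 closed) | COC(OC)CC[C@H](COCc1ccc(OC)cc1)CCC2=C(C)[C@@H]3[C@H](CO[Si](C)(C)C(C)(C)C)CC[C@]3(C)[C@@H](O[Si](C)(C)C(C)(C)C)[C@@H]2O[Si](C)(C)C(C)(C)C | intermediate
41 | C1 primary alcohol | COC(OC)CC[C@H](COCc1ccc(OC)cc1)CCC2=C(C)[C@@H]3[C@H](CO)CC[C@]3(C)[C@@H](O[Si](C)(C)C(C)(C)C)[C@@H]2O[Si](C)(C)C(C)(C)C | intermediate
42 | C1 aldehyde | COC(OC)CC[C@H](COCc1ccc(OC)cc1)CCC2=C(C)[C@@H]3[C@H](C=O)CC[C@]3(C)[C@@H](O[Si](C)(C)C(C)(C)C)[C@@H]2O[Si](C)(C)C(C)(C)C | intermediate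
43 | C1 methyl carbinol (both C1 epimers) | COC(OC)CC[C@H](COCc1ccc(OC)cc1)CCC2=C(C)[C@@H]3[C@H](C(C)O)CC[C@]3(C)[C@@H](O[Si](C)(C)C(C)(C)C)[C@@H]2O[Si](C)(C)C(C)(C)C | intermediate
44 | C1 methyl ketone | COC(OC)CC[C@H](COCc1ccc(OC)cc1)CCC2=C(C)[C@@H]3[C@H](C(C)=O)CC[C@]3(C)[C@@H](O[Si](C)(C)C(C)(C)C)[C@@H]2O[Si](C)(C)C(C)(C)C | intermediate
45 | terminal potassium enolate of 44 | [K+].COC(OC)CC[C@H](COCc1ccc(OC)cc1)CCC2=C(C)[C@@H]3[C@H](C(=C)[O-])CC[C@]3(C)[C@@H](O[Si](C)(C)C(C)(C)C)[C@@H]2O[Si](C)(C)C(C)(C)C | intermediate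
46 | C1 alkenyl triflate | COC(OC)CC[C@H](COCc1ccc(OC)cc1)CCC2=C(C)[C@@H]3[C@H](C(=C)OS(=O)(=O)C(F)(F)F)CC[C@]3(C)[C@@H](O[Si](C)(C)C(C)(C)C)[C@@H]2O[Si](C)(C)C(C)(C)C | intermediate
47 | C2 aldehyde with C1 alkenyl triflate | O=CCC[C@H](COCc1ccc(OC)cc1)CCC2=C(C)[C@@H]3[C@H](C(=C)OS(=O)(=O)C(F)(F)F)CC[C@]3(C)[C@@H](O[Si](C)(C)C(C)(C)C)[C@@H]2O[Si](C)(C)C(C)(C)C | intermediate
48 | tricyclic allylic alcohol (both C2 epimers) | C=C1C(O)CC[C@H](COCc4ccc(OC)cc4)CCC2=C(C)[C@@H]3[C@H]1CC[C@]3(C)[C@@H](O[Si](C)(C)C(C)(C)C)[C@@H]2O[Si](C)(C)C(C)(C)C | intermediate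
49 | tricyclic α-methylene ketone (C2 ketone) | C=C1C(=O)CC[C@H](COCc4ccc(OC)cc4)CCC2=C(C)[C@@H]3[C@H]1CC[C@]3(C)[C@@H](O[Si](C)(C)C(C)(C)C)[C@@H]2O[Si](C)(C)C(C)(C)C | intermediate
50 | (2S)-allylic alcohol | C=C1[C@@H](O)CC[C@H](COCc4ccc(OC)cc4)CCC2=C(C)[C@@H]3[C@H]1CC[C@]3(C)[C@@H](O[Si](C)(C)C(C)(C)C)[C@@H]2O[Si](C)(C)C(C)(C)C | intermediate
51 | C2 / C5-hydroxymethyl diol, C15/C16 bis-TBS ether | C=C1[C@@H](O)CC[C@H](CO)CCC2=C(C)[C@@H]3[C@H]1CC[C@]3(C)[C@@H](O[Si](C)(C)C(C)(C)C)[C@@H]2O[Si](C)(C)C(C)(C)C | intermediate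
52 | diacetate, C15/C16 bis-TBS ether | C=C1[C@@H](OC(C)=O)CC[C@H](COC(C)=O)CCC2=C(C)[C@@H]3[C@H]1CC[C@]3(C)[C@@H](O[Si](C)(C)C(C)(C)C)[C@@H]2O[Si](C)(C)C(C)(C)C | intermediate
53 | CNP0193272.1 | C=C1[C@@H](OC(C)=O)CC[C@H](COC(C)=O)CCC2=C(C)[C@@H]3[C@H]1CC[C@]3(C)[C@@H](O)[C@@H]2O | target

**Step count**
Total: 39 steps. Longest linear sequence: 31 steps (steps 1–10, 12–15 and 23–39, from ethyl (S)-lactate).

**Steps most likely to fail**

Step 10 (epoxide ring contraction). The risk is a 1,2-hydride shift from C15 after ring flip of the ionised epoxide, which would give the 2-methylcyclohexanone, or loss of stereospecificity if chloride opens the epoxide before migration. Fallback: a halohydrin relay from the diastereomeric epoxide. Setting out from diol 10, stepwise silylation (TBSCl, then TESCl) gives the primary TBS ether F1 and then the bis-silyl alkene F2. mCPBA should epoxidise F2 on the face away from the two arms to give the anti-epoxide F3. MgBr2·OEt2 opens F3 at the tertiary C14 with inversion to the trans-bromohydrin F4, whose diequatorial conformer holds the C15–C10 bond antiperiplanar to C14–Br and the C15–H bond gauche to it. Warming its magnesium alkoxide (or adding AgBF4) then triggers the classical halohydrin semipinacol ring contraction with a second inversion at C14. The two inversions lead to the same aldehyde 14, where the route is rejoined.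

Step 27 (ring-closing metathesis to the tetrasubstituted alkene). The risk is slow loading of the ruthenium carbene on either hindered 1,1-disubstituted alkene, so that catalyst decay and alkene isomerisation outrun ring closure. Fallback: reductive carbonyl coupling. Setting out from diketone 38, a McMurry reaction with low-valent titanium (TiCl3(DME)1.5, Zn–Cu couple, DME, reflux) should join C8 and C9 directly and close ring B, which bypasses step 26. No new compound is made on the way (F0), and the route is rejoined at 40.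

Step 34 (NHK macrocyclisation). The risk is intermolecular coupling or simple reduction of the alkenyl triflate competing with closure of the eleven-membered ring. Fallback: nickel-catalysed reductive alkyne–aldehyde macrocyclisation. Setting out from alkenyl triflate 46, elimination with LiN(iPr)2 gives the terminal alkyne F5, and acetal hydrolysis as in step 33 gives the ynal F6. Ni(cod)2 with a bulky N-heterocyclic carbene ligand and Et3SiH should join the aldehyde carbon to the internal alkyne carbon (exocyclic mode) to give the triethylsilyl ether F7. PPTS in methanol removes the TES group and returns the route to 48.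

**Further compounds**
F1 | step 10 | primary TBS ether of diol 10 | CC1=C[C@H]([C@H](C)O)[C@H](CO[Si](C)(C)C(C)(C)C)CC1
F2 | step 10 | bis-silyl alkene (C1–O-TBS, C9–O-TES) | CC1=C[C@H]([C@H](C)O[Si](CC)(CC)CC)[C@H](CO[Si](C)(C)C(C)(C)C)CC1
F3 | step 10 | anti-epoxide (oxygen trans to both arms) | C[C@@]12CC[C@@H](CO[Si](C)(C)C(C)(C)C)[C@@H]([C@H](C)O[Si](CC)(CC)CC)[C@@H]1O2
F4 | step 10 | trans-bromohydrin (C14 bromide, C15 hydroxyl) | C[C@]1(Br)CC[C@@H](CO[Si](C)(C)C(C)(C)C)[C@@H]([C@H](C)O[Si](CC)(CC)CC)[C@@H]1O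
F0 | step 27 | none | none
F5 | step 34 | C11 ethynyl acetal | COC(OC)CC[C@H](COCc1ccc(OC)cc1)CCC2=C(C)[C@@H]3[C@H](C#C)CC[C@]3(C)[C@@H](O[Si](C)(C)C(C)(C)C)[C@@H]2O[Si](C)(C)C(C)(C)C
F6 | step 34 | ynal | O=CCC[C@H](COCc1ccc(OC)cc1)CCC2=C(C)[C@@H]3[C@H](C#C)CC[C@]3(C)[C@@H](O[Si](C)(C)C(C)(C)C)[C@@H]2O[Si](C)(C)C(C)(C)C
F7 | step 34 | triethylsilyl ether of 48 | C=C1C(O[Si](CC)(CC)CC)CC[C@H](COCc4ccc(OC)cc4)CCC2=C(C)[C@@H]3[C@H]1CC[C@]3(C)[C@@H](O[Si](C)(C)C(C)(C)C)[C@@H]2O[Si](C)(C)C(C)(C)C
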